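## The problem

The target 17 is a depside: two hexasubstituted benzene rings joined by a single ester. It has no ring fusion and no stereocentre, so no configuration has to be set and no centre controls another. The difficulty is the ester itself. Its acyl carbon C1' lies between C2' (OCH3) and C6' (CH3) of ring B, and its oxygen sits on C4 of ring A between the C3 and C5 methyl groups. A union by acyl substitution therefore has to pass through a tetrahedral intermediate hemmed in by four ortho substituents. Ring A also carries the C1 methyl ester and the C2 hydroxyl hydrogen-bonded to it. Ring B carries three different oxygen functions (C2' OCH3, C4' OH, the carboxyl) and chlorine at C5', each of which must be placed unambiguously. The groups that will not survive rough treatment are the depside ester and the methyl ester (hydroxide, alkoxide), the free phenols (peracids, trivalent iodine) and the aryl chloride (hydrogenolysis). The feature that opens a way round the crowded acyl carbon is C4 of ring A. It has two ortho methyl groups, no ortho hydrogen and a para ester, which is the profile of an aryl group that a diaryliodonium salt passes to an oxygen nucleophile in preference to an electron-rich partner aryl. The ester can therefore be made at the aryl–oxygen bond, with the ring B carboxylate oxygen as nucleophile.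

## Retrosynthesis

**17 from 16.** The last cut removes two protecting groups: the acetyl group on O2 of ring A and the methoxymethyl (MOM) group on O4' of ring B. The acetate shields the only phenol of ring A from the peracid and from trivalent iodine, and stops it competing as an O-nucleophile. The MOM ether does the same for the C4' hydroxyl of ring B, which as a phenoxide would be arylated faster than the carboxylate. Both should fall in one acid methanolysis. The depside ester is shielded by its four ortho substituents, and exchange at the methyl ester is degenerate in methanol.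

**16 from 8 and 13.** The bond cut is O–C4, the aryl–oxygen bond of the ester, not the acyl–oxygen bond next to it. Cutting at the acyl carbon would require a ring A with two free hydroxyls to be told apart, and an acyl substitution between two di-ortho-substituted partners. Cutting at C4 makes the carboxylate oxygen the nucleophile, one atom away from the congestion, and makes ring A the electrophile as the iodonium salt 8. It also means ring A needs only one oxygen from the start, because the C4 oxygen arrives with ring B. Each precursor is a single benzene ring with all its carbons in place. The forward reaction must transfer the ring A aryl and not the 2,4,6-trimethoxyphenyl group, and must tolerate the acetate, the MOM ether, the methyl ester and the aryl chloride.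

**8 from 5 and 6.** The iodine–carbon bond to the trimethoxyphenyl ring is cut. Forward, the aryl iodide 5 is oxidised to the hydroxy(tosyloxy)iodoarene 7, which substitutes 1,3,5-trimethoxybenzene 6 in the same flask. The trimethoxyphenyl ring is chosen as the non-transferring group because it is electron-rich and 6 is cheap. The step requires that the acetate of 5 survive an acidic peracid medium.

**5 from 1.** The C4–I bond is cut back to the acetate 4, in which C4 is the only ring C–H and lies between two methyl groups. Acetylation comes before iodination so that the electrophile does not meet a free phenol whose ortho and para positions are all substituted. Ester 4 comes from the salicylate 3, 3 from the acid 2 by O-alkylation of the carboxylate, and 2 from 2,4,5-trimethylphenol 1 by ortho carboxylation, which forms the C1–carboxyl bond. In 1 the para position and one ortho position are blocked by methyl groups, so only the carbon that becomes C1 can be carboxylated.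

**13 from 9.** The acid 13 comes from its methyl ester 12 by hydrolysis, 12 from 11 by O-methylation at C2', 11 from 10 by MOM protection at C4', and 10 from atraric acid 9 by chlorination at C5'. Atraric acid already holds every carbon of ring B and both oxygens. C5' is its only ring C–H, so the chlorine can go nowhere else. The two hydroxyls are distinguished by the hydrogen bond of the C2' hydroxyl to the ester. The demanding step is hydrolysis of the di-ortho-substituted ester 12.

## Roads not taken

Alternative 1: Ring A is cut at C1–C6 and C3–C4 and built from two acyclic esters, methyl 3-oxopentanoate A1 and methyl tiglate A2. Under alkoxide base the central carbon of A1 adds to the β-carbon of A2 (C1–C6), and the ethyl-side enolate then closes onto the tiglate ester (C3–C4). The product is the dihydroresorcylate A3, methyl 3,5,6-trimethyl-2,4-dioxocyclohexane-1-carboxylate, as a mixture of diastereomers and enol forms. Dehydrogenation would give the ring A resorcylate A4. The merit is economy: bulk starting materials, all six ring A substituents set in one operation, and both oxygens present. The weak points are the Michael addition to an α,β-dimethyl acrylate, which is slow and reversible, and the aromatisation of a ring with no unsubstituted carbon. More important, this road makes ring A only. The depside ester would still have to be formed by acylating the C4 hydroxyl of A4 at the crowded acyl carbon of a ring B acid such as 13. In the count of steps to an aromatic ring A this road is shorter than the five steps to 8. Against that, the chosen plan has an ester-forming step that avoids the hindered carbonyl, needs no selection between two ring A hydroxyls, and starts from an aromatic ring that needs no dehydrogenation.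

Alternative 2: Ring A is cut at C5–C6, C2–C3, C4–C5 and C1–C2 and assembled by a vinylketene benzannulation. Photochemical Wolff rearrangement of the diazo enone A5 (C5–C6) would give a vinylketene. This adds the siloxyalkyne A6 (C2–C3, C4–C5), and four-electron ring opening followed by six-electron electrocyclisation (C1–C2) closes the ring. The product is A7, methyl 2-hydroxy-3,5,6-trimethyl-4-(triisopropylsilyloxy)benzoate. Its merits are full regiocontrol over all six positions and two oxygens that emerge already differentiated, which the first alternative does not offer. Its weak points are the preparation of A5 and A6, a photochemical step, and again the need to desilylate and acylate the C4 oxygen by acyl substitution. It is convergent but no shorter than the route to 8. The chosen plan obtains the same differentiation more simply, by having only one oxygen on ring A until the coupling.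

Alternative 3: Here ring B is cut, at C1'–C2' and C5'–C6'. The ring A hydroxyl at C4 would first be acylated with a slim alkynoyl group to give the but-2-ynoate A8, made from A4. A8 would then react with the ketene-acetal diene A9 in a [4+2] addition, and elimination of one methoxy group with desilylation would aromatise ring B. The product is the chlorine-free depside A10, which has a single ring C–H at C5' for a final chlorination. This road also avoids the crowded acyl substitution, and does so without hypervalent iodine. Its late chlorination is unambiguous. In these respects it is as good as the chosen plan. Its weak points are that it still needs a ring A with both oxygens (A4), that a β-methyl alkynoate is a sluggish dienophile, that the aryl ester of A8 can transfer its acyl group to the nucleophilic diene, and that the last chlorination takes place beside a very electron-rich ring A. The chosen plan takes both rings ready-made from commercial aromatics and introduces the chlorine on atraric acid before any sensitive group is present.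

Key step: step 10

Remark: the target is achiral. Ring A is numbered C1 (CO2CH3) to C6 and ring B C1' (acyl carbon), C2' (OCH3), C3' (CH3), C4' (OH), C5' (Cl), C6' (CH3). In the systematic names of ring B intermediates, C5' is benzoate position 3. Compounds 1, 6 and 9 are taken as commercially available.

## Route

Step 1
Reactants: 1 2,4,5-trimethylphenol
Product: 2 2-hydroxy-3,5,6-trimethylbenzoic acid
Conditions: K2CO3, CO2 (50 bar), 180 °C, autoclave; then aq. HCl
Reagents that add atoms: carbon dioxide, O=C=O
Why: Kolbe–Schmitt carboxylation of the potassium phenoxide; the para position and one ortho position of 1 are blocked by methyl groups, so CO2 can enter only at the free ortho carbon, which becomes C1 of ring A.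

Step 2
Reactants: 2 2-hydroxy-3,5,6-trimethylbenzoic acid
Product: 3 methyl 2-hydroxy-3,5,6-trimethylbenzoate
Conditions: MeI, KHCO3, DMF, rt
Reagents that add atoms: iodomethane, CI
Why: O-alkylation of the carboxylate (SN2 on MeI); hydrogencarbonate leaves the hydrogen-bonded phenol un-ionised, and alkylation at oxygen avoids acyl substitution at the di-ortho-substituted carboxyl.

Step 3
Reactants: 3 methyl 2-hydroxy-3,5,6-trimethylbenzoate
Product: 4 methyl 2-acetoxy-3,5,6-trimethylbenzoate
Conditions: Ac2O, pyridine, DMAP (cat.), rt to 50 °C
Reagents that add atoms: acetic anhydride, CC(=O)OC(C)=O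
Why: DMAP-catalysed acylation of the phenol; the acetate masks the only oxidisable group of ring A before the iodination and the peracid step.

Step 4
Reactants: 4 methyl 2-acetoxy-3,5,6-trimethylbenzoate
Product: 5 methyl 2-acetoxy-4-iodo-3,5,6-trimethylbenzoate
Conditions: NIS, TfOH, CH2Cl2, 0 °C to rt
Reagents that add atoms: N-iodosuccinimide, O=C1CCC(=O)N1I
Why: Electrophilic aromatic iodination with acid-activated NIS, a combination that iodinates deactivated arenes; C4 is the only ring C–H and is flanked by two activating methyl groups, and the acetate prevents ipso attack and dienone formation at the phenol.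

Step 5
Reactants: 5 methyl 2-acetoxy-4-iodo-3,5,6-trimethylbenzoate; 6 1,3,5-trimethoxybenzene
Product: 8 [3-acetoxy-4-(methoxycarbonyl)-2,5,6-trimethylphenyl](2,4,6-trimethoxyphenyl)iodonium tosylate, via hydroxy(tosyloxy)iodoarene 7 (not isolated)
Conditions: mCPBA, TsOH·H2O, MeCN, 77 °C; then 6, 77 °C to rt; precipitation with Et2O
Reagents that add atoms: 4-methylbenzenesulfonic acid monohydrate, Cc1ccc(cc1)S(=O)(=O)O.O
Why: One-pot oxidation of the aryl iodide by the peracid in the presence of TsOH gives 7, whose trivalent iodine then substitutes the very electron-rich arene 6 (electrophilic aromatic substitution). This is the established one-pot preparation of aryl(trimethoxyphenyl)iodonium tosylates, and the salt should crystallise on adding ether.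

Step 6
Reactants: 9 atraric acid (methyl 2,4-dihydroxy-3,6-dimethylbenzoate)
Product: 10 methyl 3-chloro-4,6-dihydroxy-2,5-dimethylbenzoate
Conditions: SO2Cl2, Et2O, 0 °C to rt
Reagents that add atoms: sulfuryl chloride, O=S(=O)(Cl)Cl
Why: Electrophilic aromatic chlorination; C5' is the only ring C–H of 9, ortho to the C4' hydroxyl and para to the C2' hydroxyl, so one equivalent at low temperature should chlorinate only there.

Step 7
Reactants: 10 methyl 3-chloro-4,6-dihydroxy-2,5-dimethylbenzoate
Product: 11 methyl 3-chloro-6-hydroxy-4-(methoxymethoxy)-2,5-dimethylbenzoate
Conditions: MOMCl, i-Pr2NEt, CH2Cl2, 0 °C to rt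
Reagents that add atoms: chloromethyl methyl ether, COCCl
Why: O-alkylation of the more acidic, non-chelated C4' hydroxyl (para ester, ortho chlorine); the C2' hydroxyl is held by its hydrogen bond to the ester carbonyl, the usual selectivity of 2,4-dihydroxybenzoates.

Step 8
Reactants: 11 methyl 3-chloro-6-hydroxy-4-(methoxymethoxy)-2,5-dimethylbenzoate
Product: 12 methyl 3-chloro-6-methoxy-4-(methoxymethoxy)-2,5-dimethylbenzoate
Conditions: MeI, K2CO3, DMF, 50 °C
Reagents that add atoms: iodomethane, CI
Why: Williamson ether synthesis on the remaining chelated phenol, which needs carbonate and gentle heating; no other acidic or nucleophilic site is left.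

Step 9
Reactants: 12 methyl 3-chloro-6-methoxy-4-(methoxymethoxy)-2,5-dimethylbenzoate
Product: 13 3-chloro-6-methoxy-4-(methoxymethoxy)-2,5-dimethylbenzoic acid
Conditions: KOH, DMSO–H2O, 90 °C; then 1 M HCl, 0 °C, to pH 3
Reagents that add atoms: potassium hydroxide, [K+].[OH-]
Why: Saponification of a di-ortho-substituted benzoate with poorly solvated hydroxide in wet DMSO, conditions used for hindered esters; the MOM ether and aryl chloride are stable to base, and cold acidification to pH 3 spares the acetal.

Step 10
Reactants: 13 3-chloro-6-methoxy-4-(methoxymethoxy)-2,5-dimethylbenzoic acid; 8 [3-acetoxy-4-(methoxycarbonyl)-2,5,6-trimethylphenyl](2,4,6-trimethoxyphenyl)iodonium tosylate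
Product: 16 3-acetoxy-4-(methoxycarbonyl)-2,5,6-trimethylphenyl 3-chloro-6-methoxy-4-(methoxymethoxy)-2,5-dimethylbenzoate, via caesium carboxylate 14 (not isolated), via aryl(carboxylato)iodane 15 (not isolated)
Conditions: Cs2CO3 (0.5 equiv), MeOH, rt, evaporate, toluene azeotrope; then 8, toluene, 110 °C
Reagents that add atoms: none
Why: Cs2CO3 converts 13 into the caesium carboxylate 14, which displaces tosylate at the trivalent iodine of 8 to give the T-shaped aryl(carboxylato)iodane 15. Ligand coupling in 15 joins the carboxylate oxygen to the ipso carbon C4 of ring A and releases the iodoarene of the trimethoxyphenyl ring, iodine going from trivalent to monovalent. The closest known reaction type is the metal-free O-arylation of carboxylic acids with diaryliodonium salts, including aryl(trimethoxyphenyl)iodonium tosylates. No ring is closed and no stereocentre is formed. The selectivity needed is transfer of the ring A aryl and not the trimethoxyphenyl group; the C3 and C5 methyl groups (ortho effect) and the para C1 ester make C4 the more hindered and more electrophilic ipso carbon, while the electron-rich trimethoxyphenyl ring stays on iodine. Neither aryl group has a hydrogen ortho to iodine, so aryne pathways are closed. The nucleophilic atom is the carboxylate oxygen, one bond from the crowded C1', so the four ortho substituents never meet in a tetrahedral intermediate. The acetate, MOM ether, methyl ester and aryl chloride are inert to a carboxylate in hot toluene.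

Step 11
Reactants: 16 3-acetoxy-4-(methoxycarbonyl)-2,5,6-trimethylphenyl 3-chloro-6-methoxy-4-(methoxymethoxy)-2,5-dimethylbenzoate
Product: 17 3-hydroxy-4-(methoxycarbonyl)-2,5,6-trimethylphenyl 3-chloro-4-hydroxy-6-methoxy-2,5-dimethylbenzoate (the target)
Conditions: HCl (1.25 M in MeOH), 45 °C
Reagents that add atoms: none
Why: Acid-catalysed methanolysis: the MOM acetal is exchanged to dimethoxymethane and the unhindered acetyl group is transesterified to methyl acetate. The depside ester is shielded by four ortho substituents and the methyl ester undergoes only degenerate exchange, so both should remain.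

## Compound list

1 | 2,4,5-trimethylphenol | Cc1cc(C)c(O)cc1C | starting material
2 | 2-hydroxy-3,5,6-trimethylbenzoic acid | Cc1cc(C)c(O)c(C(=O)O)c1C | intermediate
3 | methyl 2-hydroxy-3,5,6-trimethylbenzoate | COC(=O)c1c(C)c(C)cc(C)c1O | intermediate
4 | methyl 2-acetoxy-3,5,6-trimethylbenzoate | COC(=O)c1c(C)c(C)cc(C)c1OC(C)=O | intermediate
5 | methyl 2-acetoxy-4-iodo-3,5,6-trimethylbenzoate | COC(=O)c1c(C)c(C)c(I)c(C)c1OC(C)=O | intermediate
6 | 1,3,5-trimethoxybenzene | COc1cc(OC)cc(OC)c1 | starting material
7 | methyl 2-acetoxy-4-[hydroxy(tosyloxy)-λ3-iodanyl]-3,5,6-trimethylbenzoate | COC(=O)c1c(C)c(C)c(I(O)OS(=O)(=O)c2ccc(C)cc2)c(C)c1OC(C)=O | intermediate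
8 | [3-acetoxy-4-(methoxycarbonyl)-2,5,6-trimethylphenyl](2,4,6-trimethoxyphenyl)iodonium tosylate | COC(=O)c1c(C)c(C)c([I+]c2c(OC)cc(OC)cc2OC)c(C)c1OC(C)=O.Cc1ccc(S(=O)(=O)[O-])cc1 | intermediate
9 | atraric acid (methyl 2,4-dihydroxy-3,6-dimethylbenzoate) | COC(=O)c1c(C)cc(O)c(C)c1O | starting material
10 | methyl 3-chloro-4,6-dihydroxy-2,5-dimethylbenzoate | COC(=O)c1c(C)c(Cl)c(O)c(C)c1O | intermediate
11 | methyl 3-chloro-6-hydroxy-4-(methoxymethoxy)-2,5-dimethylbenzoate | COC(=O)c1c(C)c(Cl)c(OCOC)c(C)c1O | intermediate
12 | methyl 3-chloro-6-methoxy-4-(methoxymethoxy)-2,5-dimethylbenzoate | COC(=O)c1c(C)c(Cl)c(OCOC)c(C)c1OC | intermediate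
13 | 3-chloro-6-methoxy-4-(methoxymethoxy)-2,5-dimethylbenzoic acid | COc1c(C)c(OCOC)c(Cl)c(C)c1C(=O)O | intermediate
14 | caesium 3-chloro-6-methoxy-4-(methoxymethoxy)-2,5-dimethylbenzoate | [Cs+].COc1c(C)c(OCOC)c(Cl)c(C)c1C(=O)[O-] | intermediate
15 | [3-acetoxy-4-(methoxycarbonyl)-2,5,6-trimethylphenyl](2,4,6-trimethoxyphenyl)-λ3-iodanyl 3-chloro-6-methoxy-4-(methoxymethoxy)-2,5-dimethylbenzoate | COC(=O)c1c(C)c(C)c(I(OC(=O)c2c(C)c(Cl)c(OCOC)c(C)c2OC)c2c(OC)cc(OC)cc2OC)c(C)c1OC(C)=O | intermediate
16 | 3-acetoxy-4-(methoxycarbonyl)-2,5,6-trimethylphenyl 3-chloro-6-methoxy-4-(methoxymethoxy)-2,5-dimethylbenzoate | COC(=O)c1c(C)c(C)c(OC(=O)c2c(C)c(Cl)c(OCOC)c(C)c2OC)c(C)c1OC(C)=O | intermediate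
17 | 3-hydroxy-4-(methoxycarbonyl)-2,5,6-trimethylphenyl 3-chloro-4-hydroxy-6-methoxy-2,5-dimethylbenzoate | COC(=O)c1c(C)c(C)c(OC(=O)c2c(C)c(Cl)c(O)c(C)c2OC)c(C)c1O | target

## Step count and risks

Total: 11 steps. Longest linear sequence: 7 steps (steps 1 to 5, 10 and 11). The ring B branch (steps 6 to 9) joins at step 10.

**Step 10 (key step).** The ligand coupling may be slow if the caesium carboxylate and the iodonium tosylate dissolve poorly in toluene. Part of the salt may then be lost to competing transfer of the trimethoxyphenyl group or to arylation of the tosylate. Traces of water or base could also open the acetate, after which the liberated phenoxide would be arylated in place of the carboxylate. The fallback gives up the aryl–oxygen disconnection for a conventional acylation. It sets out from 5 and 13 and comes back at 17.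
- Hydroxylation of 5 with Pd2(dba)3, t-BuXPhos and KOH in dioxane–water, during which the acetate is also cleaved, should give methyl 2,4-dihydroxy-3,5,6-trimethylbenzoate F1 (the same structure as A4).
- Acid 13 would be converted under neutral conditions with 1-chloro-N,N,2-trimethylprop-1-en-1-amine in CH2Cl2 into 3-chloro-6-methoxy-4-(methoxymethoxy)-2,5-dimethylbenzoyl chloride F2, conditions that spare the MOM ether.
- The non-chelated C4 hydroxyl of F1, deprotonated with NaH in THF, would be acylated by F2, which as a 2,6-disubstituted benzoyl chloride can react through an acylium-like pathway. This should give 3-hydroxy-4-(methoxycarbonyl)-2,5,6-trimethylphenyl 3-chloro-6-methoxy-4-(methoxymethoxy)-2,5-dimethylbenzoate F3.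
- The conditions of step 11 then remove the MOM group and lead to 17.

**Step 4.** The iodination may stall, because C4 is para to the ester and meta to the acetoxy group, and prolonged exposure to TfOH may detach the acetyl group. The fallback, from 4 back to 5, introduces the iodine through nitrogen.
- Nitration with NO2BF4 in sulfolane should give methyl 2-acetoxy-3,5,6-trimethyl-4-nitrobenzoate F4.
- Hydrogenation (H2, Pd/C, EtOAc) should give methyl 2-acetoxy-4-amino-3,5,6-trimethylbenzoate F5.
- Diazotisation with NaNO2 and TsOH·H2O in MeCN should give 3-acetoxy-4-(methoxycarbonyl)-2,5,6-trimethylbenzenediazonium tosylate F6, which is treated in the same flask with KI to give 5 (Sandmeyer-type iodination).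

**Step 5.** Oxidation of the hindered, ester-deactivated iodide may be incomplete. The hydrated sulfonic acid at 77 °C may also hydrolyse the acetate, and the freed phenol would then be oxidised. The fallback, from 5 back to 8, separates the oxidation from the arylation. Oxidation with NaBO3·4H2O in acetic acid at 45 °C should give the isolable methyl 2-acetoxy-4-(diacetoxy-λ3-iodanyl)-3,5,6-trimethylbenzoate F7. F7 is then condensed with 6 and TsOH·H2O in MeCN at room temperature to give 8.

**Step 9.** Hydroxide may fail to reach the carbonyl of the di-ortho-substituted ester at a temperature the rest of the molecule tolerates, and the MOM ether may be lost during acidification. The fallback, from 12 back to 13, changes the oxidation level instead of hydrolysing.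
- Reduction with diisobutylaluminium hydride in CH2Cl2 at −78 to 0 °C should give [3-chloro-6-methoxy-4-(methoxymethoxy)-2,5-dimethylphenyl]methanol F8.
- Oxidation with MnO2 in CH2Cl2 should give 3-chloro-6-methoxy-4-(methoxymethoxy)-2,5-dimethylbenzaldehyde F9.
- Pinnick oxidation (NaClO2, NaH2PO4, 2-methylbut-2-ene, t-BuOH–water) should give 13.

**Step 1.** Carboxylation next to a methyl group may proceed with low conversion, and the product may decarboxylate again at the temperature required. The fallback, from 1 back to 2, introduces the carbon at the aldehyde level. Magnesium-mediated ortho-formylation (MgCl2, Et3N, paraformaldehyde, MeCN, reflux) should give 2-hydroxy-3,5,6-trimethylbenzaldehyde F10. Oxidation with NaClO2 and sulfamic acid in aqueous dioxane then gives 2.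

## Further compounds

F1 | step 10 | methyl 2,4-dihydroxy-3,5,6-trimethylbenzoate | COC(=O)c1c(C)c(C)c(O)c(C)c1O
F2 | step 10 | 3-chloro-6-methoxy-4-(methoxymethoxy)-2,5-dimethylbenzoyl chloride | COc1c(C)c(OCOC)c(Cl)c(C)c1C(=O)Cl
F3 | step 10 | 3-hydroxy-4-(methoxycarbonyl)-2,5,6-trimethylphenyl 3-chloro-6-methoxy-4-(methoxymethoxy)-2,5-dimethylbenzoate | COC(=O)c1c(C)c(C)c(OC(=O)c2c(C)c(Cl)c(OCOC)c(C)c2OC)c(C)c1O
F4 | step 4 | methyl 2-acetoxy-3,5,6-trimethyl-4-nitrobenzoate | COC(=O)c1c(C)c(C)c([N+](=O)[O-])c(C)c1OC(C)=O
F5 | step 4 | methyl 2-acetoxy-4-amino-3,5,6-trimethylbenzoate | COC(=O)c1c(C)c(C)c(N)c(C)c1OC(C)=O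
F6 | step 4 | 3-acetoxy-4-(methoxycarbonyl)-2,5,6-trimethylbenzenediazonium tosylate | COC(=O)c1c(C)c(C)c([N+]#N)c(C)c1OC(C)=O.Cc1ccc(S(=O)(=O)[O-])cc1
F7 | step 5 | methyl 2-acetoxy-4-(diacetoxy-λ3-iodanyl)-3,5,6-trimethylbenzoate | COC(=O)c1c(C)c(C)c(I(OC(C)=O)OC(C)=O)c(C)c1OC(C)=O
F8 | step 9 | [3-chloro-6-methoxy-4-(methoxymethoxy)-2,5-dimethylphenyl]methanol | COc1c(C)c(OCOC)c(Cl)c(C)c1CO
F9 | step 9 | 3-chloro-6-methoxy-4-(methoxymethoxy)-2,5-dimethylbenzaldehyde | COc1c(C)c(OCOC)c(Cl)c(C)c1C=O
F10 | step 1 | 2-hydroxy-3,5,6-trimethylbenzaldehyde | Cc1cc(C)c(O)c(C=O)c1C
A1 | alternative 1 | methyl 3-oxopentanoate | CCC(=O)CC(=O)OC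
A2 | alternative 1 | methyl tiglate (methyl (E)-2-methylbut-2-enoate) | C/C=C(\C)C(=O)OC
A3 | alternative 1 | methyl 3,5,6-trimethyl-2,4-dioxocyclohexane-1-carboxylate (mixture of diastereomers and enol tautomers) | COC(=O)C1C(C)C(C)C(=O)C(C)C1=O
A4 | alternative 1 | methyl 2,4-dihydroxy-3,5,6-trimethylbenzoate | COC(=O)c1c(C)c(C)c(O)c(C)c1O
A5 | alternative 2 | methyl (E)-5-diazo-3-methyl-4-oxohex-2-enoate | COC(=O)/C=C(\C)C(=O)C(C)=[N+]=[N-]
A6 | alternative 2 | 1-(triisopropylsilyloxy)prop-1-yne | CC#CO[Si](C(C)C)(C(C)C)C(C)C
A7 | alternative 2 | methyl 2-hydroxy-3,5,6-trimethyl-4-(triisopropylsilyloxy)benzoate | COC(=O)c1c(C)c(C)c(O[Si](C(C)C)(C(C)C)C(C)C)c(C)c1O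
A8 | alternative 3 | 3-hydroxy-4-(methoxycarbonyl)-2,5,6-trimethylphenyl but-2-ynoate | CC#CC(=O)Oc1c(C)c(C)c(C(=O)OC)c(O)c1C
A9 | alternative 3 | 1,1-dimethoxy-2-methyl-3-(trimethylsilyloxy)buta-1,3-diene | COC(OC)=C(C)C(=C)O[Si](C)(C)C
A10 | alternative 3 | 3-hydroxy-4-(methoxycarbonyl)-2,5,6-trimethylphenyl 4-hydroxy-2-methoxy-3,6-dimethylbenzoate | COC(=O)c1c(C)c(C)c(OC(=O)c2c(C)cc(O)c(C)c2OC)c(C)c1O
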